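The C40 skeleton is cut at C11=C12 and C11′=C12′ into a ring-B acetylenic C15 phosphonium salt (from actinol), the C10 trienedial and a ring-A C15 dienal. Everything rests on ring A: its enone motif C6′(=O)–C5′(CH3)=C4′H is made by one-carbon ring expansion of a cyclopentane. Chloro(methyl)carbene adds to the silyl enol ether of (R)-4-silyloxy-2,2-dimethylcyclopentanone and the siloxy chlorocyclopropane opens, inserting C5′ with its methyl between C6′ and C4′, fixing the ring alkene and unveiling the C6′ ketone in one operation. The C3′ silyl ether then directs acetylide addition at C6′ and is inverted late to the cis-diol.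

Key step: step 4

Assumption: in step 5 the acetylide is taken to enter syn to the C4 silyloxy group (axial attack anti to the pseudoaxial C6 methyl, silyloxy pseudoequatorial), so C3′ is carried as R and inverted in step 9.

Step 1
Reactants: 1 2,2-dimethylcyclopentan-1-one
Product: 2 5,5-dimethylcyclopent-2-en-1-one
Conditions: IBX, DMSO/toluene, 70 °C
Reagents that add atoms: none
Why: IBX α,β-dehydrogenation of a ketone through its enol; only C5 carries α-hydrogens (C2 is quaternary), so a single enone should form.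

Step 2
Reactants: 2 5,5-dimethylcyclopent-2-en-1-one
Product: 4 (4R)-4-hydroxy-2,2-dimethylcyclopentan-1-one, via β-boryl ketone 3 (not isolated)
Conditions: B2pin2, CuCl (cat.), NaOtBu (cat.), Josiphos (C36H44FeP2; the ligand antipode that gives the 4R boronate is used), MeOH, THF, rt; then NaBO3·4H2O, THF/H2O, rt
Reagents that add atoms: sodium perborate, [Na+].[O-]OB=O (the hydroxyl oxygen); bis(pinacolato)diboron, CC1(C)OB(OC1(C)C)B1OC(C)(C)C(C)(C)O1 (boron of 3 only)
Why: Copper-catalysed enantioselective conjugate borylation delivers boron to the β-carbon from the face chosen by the chiral diphosphine, setting C4 as R, and perborate oxidation replaces boron by oxygen with retention.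

Step 3
Reactants: 4 (4R)-4-hydroxy-2,2-dimethylcyclopentan-1-one
Product: 5 (3R)-1,3-bis(tert-butyldimethylsilyloxy)-5,5-dimethylcyclopent-1-ene
Conditions: TBSOTf (2.4 equiv), Et3N, CH2Cl2, 0 °C
Reagents that add atoms: tert-butyldimethylsilyl triflate, CC(C)(C)[Si](C)(C)OS(=O)(=O)C(F)(F)F
Why: Silyl triflate/amine O-silylation of the alcohol with concurrent soft enolisation of the ketone; the enol ether can form only toward the CH2 group because the other α-carbon is quaternary, and the carbinol stereocentre is untouched.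

Step 4
Reactants: 5 (3R)-1,3-bis(tert-butyldimethylsilyloxy)-5,5-dimethylcyclopent-1-ene
Product: 7 (4R)-4-(tert-butyldimethylsilyloxy)-2,6,6-trimethylcyclohex-2-en-1-one, via chlorocyclopropane 6 (not isolated)
Conditions: CH3CHCl2, n-BuLi, Et2O, −40 °C → rt; then toluene, 100 °C
Reagents that add atoms: 1,1-dichloroethane, CC(Cl)Cl (C2 of 7 and its methyl)
Why: The carbenoid made from 1,1-dichloroethane and n-BuLi transfers chloro(methyl)carbene to the electron-rich enol ether double bond of 5 in a concerted [2+1] cheletropic addition that closes the cis-fused three-membered ring of 6, approaching anti to the neighbouring silyloxy group. On warming, chloride leaves while the shared C1–C5 bond of the bicyclo[3.1.0]hexane opens in a disrotatory two-electron cyclopropyl-to-allyl electrocyclic process pushed by the siloxy oxygen, and chloride then removes the silyl group from the 2-siloxyallyl cation; the six-membered ring is thus not closed by cyclisation but arises from the five-membered ring, with the carbene carbon and its methyl inserted as C5′ of ring A (C2 of 7) between the carbonyl carbon and the former enol ether CH. This is the known halocarbene ring expansion of cyclic silyl enol ethers to 2-substituted cycloalk-2-enones, driven by release of cyclopropane strain. No new stereocentre survives the step (the cyclopropane centres are destroyed on opening) and the silyloxy-bearing stereocentre is a spectator. The step needs a single site of insertion, secured because the quaternary C5 of 5 allows only one enol ether, and easy ionisation of the adduct, secured by the donor oxygen on the cyclopropane; the adduct with chlorine endo should open most readily.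

Step 5
Reactants: 7 (4R)-4-(tert-butyldimethylsilyloxy)-2,6,6-trimethylcyclohex-2-en-1-one; 8 (2E)-3-methylpent-2-en-4-yn-1-ol
Product: 9 (1R,4R)-4-(tert-butyldimethylsilyloxy)-1-[(3E)-5-hydroxy-3-methylpent-3-en-1-yn-1-yl]-2,6,6-trimethylcyclohex-2-en-1-ol
Conditions: 8, n-BuLi (2 equiv per 8), THF, −78 → 0 °C; then 7, −78 °C → rt; aq. NH4Cl
Reagents that add atoms: none
Why: 1,2-Addition of a lithium acetylide (the O,C-dilithio derivative of 8) to the hindered enone carbonyl; axial attack anti to the pseudoaxial C6 methyl, on the half-chair that keeps the silyloxy group pseudoequatorial, should place the alkynyl group cis to OTBS and set C1 as R.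

Step 6
Reactants: 9 (1R,4R)-4-(tert-butyldimethylsilyloxy)-1-[(3E)-5-hydroxy-3-methylpent-3-en-1-yn-1-yl]-2,6,6-trimethylcyclohex-2-en-1-ol
Product: 10 (2E,4E)-5-[(1R,4R)-4-(tert-butyldimethylsilyloxy)-1-hydroxy-2,6,6-trimethylcyclohex-2-en-1-yl]-3-methylpenta-2,4-dien-1-ol
Conditions: NaAlH2(OCH2CH2OCH3)2 (Red-Al), THF, 0 °C → rt; Rochelle salt work-up
Reagents that add atoms: none
Why: Alkoxide-directed trans-hydroalumination of the propargylic alcohol (Red-Al reduction) and protonolysis should give the (E)-alkene at C7′=C8′, leaving the silyl ether and the existing (E)-trisubstituted alkene untouched.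

Step 7
Reactants: 10 (2E,4E)-5-[(1R,4R)-4-(tert-butyldimethylsilyloxy)-1-hydroxy-2,6,6-trimethylcyclohex-2-en-1-yl]-3-methylpenta-2,4-dien-1-ol
Product: 11 (2E,4E)-5-[(1R,4R)-4-(tert-butyldimethylsilyloxy)-1-hydroxy-2,6,6-trimethylcyclohex-2-en-1-yl]-3-methylpenta-2,4-dienal
Conditions: MnO2, CH2Cl2, rt
Reagents that add atoms: none
Why: MnO2 oxidation of the primary allylic alcohol to the conjugated dienal; the tertiary alcohol and the silyl ether do not react and the alkene geometries are kept.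

Step 8
Reactants: 11 (2E,4E)-5-[(1R,4R)-4-(tert-butyldimethylsilyloxy)-1-hydroxy-2,6,6-trimethylcyclohex-2-en-1-yl]-3-methylpenta-2,4-dienal
Product: 12 (2E,4E)-5-[(1R,4R)-1,4-dihydroxy-2,6,6-trimethylcyclohex-2-en-1-yl]-3-methylpenta-2,4-dienal (trans-diol)
Conditions: Bu4NF (TBAF), AcOH, THF, 0 °C → rt
Reagents that add atoms: none
Why: Fluoride desilylation, buffered with acetic acid to spare the base-sensitive dienal; no stereocentre is affected.

Step 9
Reactants: 12 (2E,4E)-5-[(1R,4R)-1,4-dihydroxy-2,6,6-trimethylcyclohex-2-en-1-yl]-3-methylpenta-2,4-dienal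
Product: 13 (1S,4R)-4-hydroxy-3,5,5-trimethyl-4-[(1E,3E)-3-methyl-5-oxopenta-1,3-dien-1-yl]cyclohex-2-en-1-yl 4-nitrobenzoate
Conditions: 4-O2NC6H4CO2H, PPh3, DIAD, THF, 0 °C
Reagents that add atoms: 4-nitrobenzoic acid, OC(=O)c1ccc(cc1)[N+](=O)[O-]
Why: Mitsunobu esterification of the secondary allylic alcohol proceeds by SN2 displacement of the oxyphosphonium ion with inversion, turning the carbinol carbon (C3′) from R into S and so creating the cis-1,4 relationship; the tertiary alcohol is not activated.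

Step 10
Reactants: 13 (1S,4R)-4-hydroxy-3,5,5-trimethyl-4-[(1E,3E)-3-methyl-5-oxopenta-1,3-dien-1-yl]cyclohex-2-en-1-yl 4-nitrobenzoate
Product: 14 (2E,4E)-5-[(1R,4S)-1,4-dihydroxy-2,6,6-trimethylcyclohex-2-en-1-yl]-3-methylpenta-2,4-dienal (cis-diol)
Conditions: K2CO3 (cat.), MeOH, 0 °C
Reagents that add atoms: none
Why: Carbonate-catalysed transesterification (methanolysis) of the activated 4-nitrobenzoate frees the secondary hydroxyl without touching the stereocentres or the dienal.

Step 11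
Reactants: 15 (4R,6R)-4-hydroxy-2,2,6-trimethylcyclohexan-1-one (actinol)
Product: 16 (4R,6R)-2,2,6-trimethyl-4-(triethylsilyloxy)cyclohexan-1-one
Conditions: TESCl, imidazole, CH2Cl2, 0 °C → rt
Reagents that add atoms: chlorotriethylsilane, CC[Si](Cl)(CC)CC
Why: Imidazole-promoted silylation protects the secondary alcohol for the enolate chemistry; the stereocentres are unchanged.

Step 12
Reactants: 16 (4R,6R)-2,2,6-trimethyl-4-(triethylsilyloxy)cyclohexan-1-one
Product: 17 (4R)-2,6,6-trimethyl-4-(triethylsilyloxy)cyclohex-1-en-1-yl trifluoromethanesulfonate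
Conditions: LiN(i-Pr)2 (LDA), THF, −78 °C; PhNTf2, −78 °C → rt
Reagents that add atoms: N-phenylbis(trifluoromethanesulfonimide), O=S(=O)(N(c1ccccc1)S(=O)(=O)C(F)(F)F)C(F)(F)F
Why: Deprotonation at C6, the only α-carbon bearing hydrogen, and O-triflation of the enolate give the tetrasubstituted enol triflate; the C6 stereocentre is removed on purpose and C4 is retained.

Step 13
Reactants: 17 (4R)-2,6,6-trimethyl-4-(triethylsilyloxy)cyclohex-1-en-1-yl trifluoromethanesulfonate; 8 (2E)-3-methylpent-2-en-4-yn-1-ol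
Product: 18 (2E)-3-methyl-5-[(4R)-2,6,6-trimethyl-4-(triethylsilyloxy)cyclohex-1-en-1-yl]pent-2-en-4-yn-1-ol
Conditions: Pd(PPh3)4 (cat.), CuI (cat.), i-Pr2NH, THF, rt
Reagents that add atoms: none
Why: Sonogashira coupling of the enol triflate with the terminal alkyne of 8 forms the C6–C7 bond and keeps the (E)-alkene of 8.

Step 14
Reactants: 18 (2E)-3-methyl-5-[(4R)-2,6,6-trimethyl-4-(triethylsilyloxy)cyclohex-1-en-1-yl]pent-2-en-4-yn-1-ol
Product: 19 [(2E)-5-[(4R)-4-hydroxy-2,6,6-trimethylcyclohex-1-en-1-yl]-3-methylpent-2-en-4-yn-1-yl]triphenylphosphonium bromide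
Conditions: PPh3·HBr, MeOH/CH2Cl2, rt
Reagents that add atoms: triphenylphosphine hydrobromide, [Br-].[PH+](c1ccccc1)(c1ccccc1)c1ccccc1
Why: Acid-promoted substitution of the primary allylic alcohol by triphenylphosphine (phosphonium salt formation) with concurrent methanolysis of the acid-labile triethylsilyl ether; the secondary homoallylic alcohol and its stereocentre are unaffected.

Step 15
Reactants: 19 [(2E)-5-[(4R)-4-hydroxy-2,6,6-trimethylcyclohex-1-en-1-yl]-3-methylpent-2-en-4-yn-1-yl]triphenylphosphonium bromide; 20 (2E,4E,6E)-2,7-dimethylocta-2,4,6-trienedial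
Product: 21 (2E,4E,6E,8E,10E)-13-[(4R)-4-hydroxy-2,6,6-trimethylcyclohex-1-en-1-yl]-2,7,11-trimethyltrideca-2,4,6,8,10-pentaen-12-ynal
Conditions: NaOMe, MeOH/CH2Cl2, 0 °C → rt (20 in excess); then EtOAc, reflux (Z→E)
Reagents that add atoms: none
Why: Wittig olefination of one aldehyde group of excess 20 by the semi-stabilised ylide of 19 forms C11=C12; the hindered (11Z) isomer formed alongside should isomerise thermally to (E).

Step 16
Reactants: 21 (2E,4E,6E,8E,10E)-13-[(4R)-4-hydroxy-2,6,6-trimethylcyclohex-1-en-1-yl]-2,7,11-trimethyltrideca-2,4,6,8,10-pentaen-12-ynal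
Product: 22 (2E,4E,6E,8E,10E)-13-[(4R)-4-hydroxy-2,6,6-trimethylcyclohex-1-en-1-yl]-2,7,11-trimethyltrideca-2,4,6,8,10-pentaen-12-yn-1-ol
Conditions: NaBH4, MeOH/CH2Cl2, 0 °C
Reagents that add atoms: none
Why: Borohydride 1,2-reduction of the polyenal to the allylic alcohol; nothing else in the molecule is reducible under these conditions.

Step 17
Reactants: 22 (2E,4E,6E,8E,10E)-13-[(4R)-4-hydroxy-2,6,6-trimethylcyclohex-1-en-1-yl]-2,7,11-trimethyltrideca-2,4,6,8,10-pentaen-12-yn-1-ol
Product: 23 [(2E,4E,6E,8E,10E)-13-[(4R)-4-hydroxy-2,6,6-trimethylcyclohex-1-en-1-yl]-2,7,11-trimethyltrideca-2,4,6,8,10-pentaen-12-yn-1-yl]triphenylphosphonium bromide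
Conditions: PPh3·HBr, MeOH/CH2Cl2, rt
Reagents that add atoms: triphenylphosphine hydrobromide, [Br-].[PH+](c1ccccc1)(c1ccccc1)c1ccccc1
Why: Phosphonium salt formation from the polyenyl allylic alcohol, as in step 14; the ring hydroxyl is not allylic and stays.

Step 18
Reactants: 23 [(2E,4E,6E,8E,10E)-13-[(4R)-4-hydroxy-2,6,6-trimethylcyclohex-1-en-1-yl]-2,7,11-trimethyltrideca-2,4,6,8,10-pentaen-12-yn-1-yl]triphenylphosphonium bromide; 14 (2E,4E)-5-[(1R,4S)-1,4-dihydroxy-2,6,6-trimethylcyclohex-2-en-1-yl]-3-methylpenta-2,4-dienal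
Product: 24 (all-E)-(3R,3′S,6′R)-7,8-didehydro-β,ε-carotene-3,3′,6′-triol (CNP0113828.1)
Conditions: NaOMe, MeOH/CH2Cl2, 0 °C → rt; then EtOH, reflux, dark (Z→E at C11′=C12′)
Reagents that add atoms: none
Why: Wittig olefination joins C11′ of 14 to C12′ of the ylide from 23 with all hydroxyl groups left free; the (11′Z) isomer formed alongside should isomerise thermally, and all stereocentres are spectators.

Compound list
1 | 2,2-dimethylcyclopentan-1-one | CC1(C)CCCC1=O | starting material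
2 | 5,5-dimethylcyclopent-2-en-1-one | CC1(C)CC=CC1=O | intermediate
3 | (4R)-2,2-dimethyl-4-(4,4,5,5-tetramethyl-1,3,2-dioxaborolan-2-yl)cyclopentan-1-one | CC1(C)C[C@@H](B2OC(C)(C)C(C)(C)O2)CC1=O | intermediate
4 | (4R)-4-hydroxy-2,2-dimethylcyclopentan-1-one | CC1(C)C[C@@H](O)CC1=O | intermediate
5 | (3R)-1,3-bis(tert-butyldimethylsilyloxy)-5,5-dimethylcyclopent-1-ene | CC1(C)C[C@@H](O[Si](C)(C)C(C)(C)C)C=C1O[Si](C)(C)C(C)(C)C | intermediate
6 | (4R)-6-chloro-2,2,6-trimethyl-1,4-bis(tert-butyldimethylsilyloxy)bicyclo[3.1.0]hexane (mixture at the cyclopropane carbons) | CC1(Cl)C2[C@H](O[Si](C)(C)C(C)(C)C)CC(C)(C)C12O[Si](C)(C)C(C)(C)C | intermediate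
7 | (4R)-4-(tert-butyldimethylsilyloxy)-2,6,6-trimethylcyclohex-2-en-1-one | CC1=C[C@H](O[Si](C)(C)C(C)(C)C)CC(C)(C)C1=O | intermediate
8 | (2E)-3-methylpent-2-en-4-yn-1-ol | C#C/C(C)=C/CO | starting material
9 | (1R,4R)-4-(tert-butyldimethylsilyloxy)-1-[(3E)-5-hydroxy-3-methylpent-3-en-1-yn-1-yl]-2,6,6-trimethylcyclohex-2-en-1-ol | CC1=C[C@H](O[Si](C)(C)C(C)(C)C)CC(C)(C)[C@]1(O)C#C/C(C)=C/CO | intermediate
10 | (2E,4E)-5-[(1R,4R)-4-(tert-butyldimethylsilyloxy)-1-hydroxy-2,6,6-trimethylcyclohex-2-en-1-yl]-3-methylpenta-2,4-dien-1-ol | CC1=C[C@H](O[Si](C)(C)C(C)(C)C)CC(C)(C)[C@]1(O)/C=C/C(C)=C/CO | intermediate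
11 | (2E,4E)-5-[(1R,4R)-4-(tert-butyldimethylsilyloxy)-1-hydroxy-2,6,6-trimethylcyclohex-2-en-1-yl]-3-methylpenta-2,4-dienal | CC1=C[C@H](O[Si](C)(C)C(C)(C)C)CC(C)(C)[C@]1(O)/C=C/C(C)=C/C=O | intermediate
12 | (2E,4E)-5-[(1R,4R)-1,4-dihydroxy-2,6,6-trimethylcyclohex-2-en-1-yl]-3-methylpenta-2,4-dienal | CC1=C[C@H](O)CC(C)(C)[C@]1(O)/C=C/C(C)=C/C=O | intermediate
13 | (1S,4R)-4-hydroxy-3,5,5-trimethyl-4-[(1E,3E)-3-methyl-5-oxopenta-1,3-dien-1-yl]cyclohex-2-en-1-yl 4-nitrobenzoate | CC1=C[C@@H](OC(=O)c2ccc(cc2)[N+](=O)[O-])CC(C)(C)[C@]1(O)/C=C/C(C)=C/C=O | intermediate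
14 | (2E,4E)-5-[(1R,4S)-1,4-dihydroxy-2,6,6-trimethylcyclohex-2-en-1-yl]-3-methylpenta-2,4-dienal | CC1=C[C@@H](O)CC(C)(C)[C@]1(O)/C=C/C(C)=C/C=O | intermediate
15 | (4R,6R)-4-hydroxy-2,2,6-trimethylcyclohexan-1-one (actinol) | O=C1[C@H](C)C[C@@H](O)CC1(C)C | starting material
16 | (4R,6R)-2,2,6-trimethyl-4-(triethylsilyloxy)cyclohexan-1-one | O=C1[C@H](C)C[C@@H](O[Si](CC)(CC)CC)CC1(C)C | intermediate
17 | (4R)-2,6,6-trimethyl-4-(triethylsilyloxy)cyclohex-1-en-1-yl trifluoromethanesulfonate | FC(F)(F)S(=O)(=O)OC1=C(C)C[C@@H](O[Si](CC)(CC)CC)CC1(C)C | intermediate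
18 | (2E)-3-methyl-5-[(4R)-2,6,6-trimethyl-4-(triethylsilyloxy)cyclohex-1-en-1-yl]pent-2-en-4-yn-1-ol | OC/C=C(\C)C#CC1=C(C)C[C@@H](O[Si](CC)(CC)CC)CC1(C)C | intermediate
19 | [(2E)-5-[(4R)-4-hydroxy-2,6,6-trimethylcyclohex-1-en-1-yl]-3-methylpent-2-en-4-yn-1-yl]triphenylphosphonium bromide | [Br-].c1ccc(cc1)[P+](c1ccccc1)(c1ccccc1)C/C=C(\C)C#CC1=C(C)C[C@@H](O)CC1(C)C | intermediate
20 | (2E,4E,6E)-2,7-dimethylocta-2,4,6-trienedial | O=C/C(C)=C/C=C/C=C(\C)C=O | starting material
21 | (2E,4E,6E,8E,10E)-13-[(4R)-4-hydroxy-2,6,6-trimethylcyclohex-1-en-1-yl]-2,7,11-trimethyltrideca-2,4,6,8,10-pentaen-12-ynal | O=C/C(C)=C/C=C/C=C(C)/C=C/C=C(\C)C#CC1=C(C)C[C@@H](O)CC1(C)C | intermediate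
22 | (2E,4E,6E,8E,10E)-13-[(4R)-4-hydroxy-2,6,6-trimethylcyclohex-1-en-1-yl]-2,7,11-trimethyltrideca-2,4,6,8,10-pentaen-12-yn-1-ol | OC/C(C)=C/C=C/C=C(C)/C=C/C=C(\C)C#CC1=C(C)C[C@@H](O)CC1(C)C | intermediate
23 | [(2E,4E,6E,8E,10E)-13-[(4R)-4-hydroxy-2,6,6-trimethylcyclohex-1-en-1-yl]-2,7,11-trimethyltrideca-2,4,6,8,10-pentaen-12-yn-1-yl]triphenylphosphonium bromide | [Br-].c1ccc(cc1)[P+](c1ccccc1)(c1ccccc1)C/C(C)=C/C=C/C=C(C)/C=C/C=C(\C)C#CC1=C(C)C[C@@H](O)CC1(C)C | intermediate
24 | (all-E)-(3R,3′S,6′R)-7,8-didehydro-β,ε-carotene-3,3′,6′-triol | CC1=C[C@@H](O)CC(C)(C)[C@]1(O)/C=C/C(C)=C/C=C/C(C)=C/C=C/C=C(C)/C=C/C=C(\C)C#CC1=C(C)C[C@@H](O)CC1(C)C | target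

Total step count: 18. Longest linear sequence: 11 steps (steps 1–10 and 18).

Steps most likely to fail

Step 4 (carbene ring expansion). The carbenoid may collapse to vinyl chloride by 1,2-hydrogen shift faster than it transfers to the hindered enol ether, or an exo-chloro adduct may fail to ionise. The fallback sets out from 5 and comes back at 7. Dibromocarbene (CHBr3, KOtBu, pentane, −20 °C → rt) would give (4R)-6,6-dibromo-2,2-dimethyl-1,4-bis(tert-butyldimethylsilyloxy)bicyclo[3.1.0]hexane F1, which always has an endo halogen. On warming (toluene, 80 °C) it should open to the ring-expanded bromo enone (4R)-2-bromo-4-(tert-butyldimethylsilyloxy)-6,6-dimethylcyclohex-2-en-1-one F2. Suzuki methylation of F2 (trimethylboroxine, Pd(dppf)Cl2, K2CO3, dioxane, 80 °C) would then give 7.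

Step 5 (acetylide addition). Poor facial discrimination at the carbonyl, or vinylogous deprotonation of the enone by the basic dianion, would erode the configuration at the new carbinol carbon or the conversion. The fallback sets out from 7 and comes back at 9. The smaller and less basic HC≡CMgBr with CeCl3 (THF, −78 °C) would give (1S,4R)-4-(tert-butyldimethylsilyloxy)-1-ethynyl-2,6,6-trimethylcyclohex-2-en-1-ol F3 (same spatial arrangement as in 9), purified as one diastereomer. Sonogashira coupling of F3 with (E)-3-iodobut-2-en-1-ol (Pd(PPh3)4, CuI, i-Pr2NH, THF, rt) would then build the enyne side chain of 9.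

Step 9 (Mitsunobu inversion). Transannular attack of the tertiary hydroxyl on the activated secondary carbon (oxygen bridge), elimination to a triene, or capture of the betaine by the aldehyde would consume the material. The fallback sets out from 11 and comes back at 24, correcting C3′ by late redox chemistry instead of substitution. Wittig coupling of 11 with 23 (NaOMe, MeOH/CH2Cl2; thermal Z→E) would give (3R,3′R,6′R)-3′-O-(tert-butyldimethylsilyl)-7,8-didehydro-β,ε-carotene-3,3′,6′-triol F4. Bu4NF would free the 3′-epimeric triol (3R,3′R,6′R)-7,8-didehydro-β,ε-carotene-3,3′,6′-triol F5. MnO2 would oxidise only the allylic 3′-hydroxyl (the ring-B hydroxyl is not allylic) to (3R,6′R)-3,6′-dihydroxy-7,8-didehydro-β,ε-caroten-3′-one F6. Luche reduction of F6 (NaBH4, CeCl3·7H2O, MeOH, −40 °C) should give 24 together with F5, which is separated and returned to the oxidation.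

Further compounds
F1 | step 4 | (4R)-6,6-dibromo-2,2-dimethyl-1,4-bis(tert-butyldimethylsilyloxy)bicyclo[3.1.0]hexane | BrC1(Br)C2[C@H](O[Si](C)(C)C(C)(C)C)CC(C)(C)C12O[Si](C)(C)C(C)(C)C
F2 | step 4 | (4R)-2-bromo-4-(tert-butyldimethylsilyloxy)-6,6-dimethylcyclohex-2-en-1-one | BrC1=C[C@H](O[Si](C)(C)C(C)(C)C)CC(C)(C)C1=O
F3 | step 5 | (1S,4R)-4-(tert-butyldimethylsilyloxy)-1-ethynyl-2,6,6-trimethylcyclohex-2-en-1-ol | CC1=C[C@H](O[Si](C)(C)C(C)(C)C)CC(C)(C)[C@]1(O)C#C
F4 | step 9 | (3R,3′R,6′R)-3′-O-(tert-butyldimethylsilyl)-7,8-didehydro-β,ε-carotene-3,3′,6′-triol | CC1=C[C@H](O[Si](C)(C)C(C)(C)C)CC(C)(C)[C@]1(O)/C=C/C(C)=C/C=C/C(C)=C/C=C/C=C(C)/C=C/C=C(\C)C#CC1=C(C)C[C@@H](O)CC1(C)C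
F5 | step 9 | (3R,3′R,6′R)-7,8-didehydro-β,ε-carotene-3,3′,6′-triol | CC1=C[C@H](O)CC(C)(C)[C@]1(O)/C=C/C(C)=C/C=C/C(C)=C/C=C/C=C(C)/C=C/C=C(\C)C#CC1=C(C)C[C@@H](O)CC1(C)C
F6 | step 9 | (3R,6′R)-3,6′-dihydroxy-7,8-didehydro-β,ε-caroten-3′-one | CC1=CC(=O)CC(C)(C)[C@]1(O)/C=C/C(C)=C/C=C/C(C)=C/C=C/C=C(C)/C=C/C=C(\C)C#CC1=C(C)C[C@@H](O)CC1(C)C
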